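**Assumption:** the target (5,6,8-trimethoxy-2-(2,5-dimethoxyphenyl)-4H-chromen-4-one) has no stereocentre, so there is no enantiomer to control; the only stereo-element on the way is the E alkene of the chalcone, and it is consumed.

**Retrosynthetic overview**
1. Open ring C of flavone 9 (O1–C2 bond and C2=C3 unsaturation) to 2'-hydroxychalcone 6, closed in the forward direction by oxidative cyclisation.
2. Cut chalcone 6 at the enone C=C (Claisen–Schmidt) into acetophenone 3 and 2,5-dimethoxybenzaldehyde 4.
3. Acetophenone 3 comes from symmetric 1,2,4,5-tetramethoxybenzene 1 by Friedel–Crafts acetylation with chelation-controlled mono-demethylation.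
4. Rings A and B are bought intact; ring C is the only ring formed, and it is formed last.

**Route**

Step 1
Reactants: 1 1,2,4,5-tetramethoxybenzene
Product: 3 1-(2-hydroxy-3,5,6-trimethoxyphenyl)ethanone, via tetramethoxyacetophenone 2 (not isolated)
Conditions: AcCl (1.2 equiv), AlCl3 (2.5 equiv), CH2Cl2, 0 °C to rt; then ice / 1 M HCl
Reagents that add atoms: acetyl chloride, CC(Cl)=O
Why: Friedel–Crafts acylation at one of the two equivalent free positions gives symmetric ketone 2, and AlCl3 chelated between the carbonyl and an ortho methoxy cleaves just one of the two equivalent ortho methyl ethers (chelation-controlled demethylation); no stereocentre is formed.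

Step 2
Reactants: 3 1-(2-hydroxy-3,5,6-trimethoxyphenyl)ethanone; 4 2,5-dimethoxybenzaldehyde
Product: 6 (E)-3-(2,5-dimethoxyphenyl)-1-(2-hydroxy-3,5,6-trimethoxyphenyl)prop-2-en-1-one, via aldol adduct 5 (not isolated)
Conditions: KOH (50% aq, excess), EtOH, rt, 24–48 h; then cold 2 M HCl
Reagents that add atoms: none
Why: Claisen–Schmidt condensation: the methyl ketone enolate adds to the non-enolisable aldehyde and E1cB loss of water gives the thermodynamically favoured E enone; any flavanone 7 formed by early ring closure converges in step 3.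

Step 3
Reactants: 6 (E)-3-(2,5-dimethoxyphenyl)-1-(2-hydroxy-3,5,6-trimethoxyphenyl)prop-2-en-1-one
Product: 9 5,6,8-trimethoxy-2-(2,5-dimethoxyphenyl)-4H-chromen-4-one, via flavanone 7 (not isolated), via 3-iodoflavanone 8 (not isolated)
Conditions: I2 (10 mol %), DMSO, 130 °C, 2–4 h; pour into ice-water, recrystallise
Reagents that add atoms: none
Why: Iodine-catalysed oxidative cyclisation: 6-endo oxa-Michael closure gives flavanone 7, iodine converts it to the 3-iodo ketone 8, and loss of hydrogen iodide from 8 gives the 4-pyranone while DMSO, the terminal oxidant, turns the hydrogen iodide back into iodine; the aryl methyl ethers are untouched and no stereocentre remains.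

**Compound list**
1 | 1,2,4,5-tetramethoxybenzene | COc1cc(OC)c(OC)cc1OC | starting material
2 | 1-(2,3,5,6-tetramethoxyphenyl)ethanone | CC(=O)c1c(OC)c(OC)cc(OC)c1OC | intermediate (not isolated)
3 | 1-(2-hydroxy-3,5,6-trimethoxyphenyl)ethanone | CC(=O)c1c(O)c(OC)cc(OC)c1OC | intermediate
4 | 2,5-dimethoxybenzaldehyde | COc1ccc(OC)c(C=O)c1 | starting material
5 | 3-(2,5-dimethoxyphenyl)-3-hydroxy-1-(2-hydroxy-3,5,6-trimethoxyphenyl)propan-1-one (racemic aldol adduct) | COc1ccc(OC)c(C(O)CC(=O)c2c(O)c(OC)cc(OC)c2OC)c1 | intermediate (not isolated)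
6 | (E)-3-(2,5-dimethoxyphenyl)-1-(2-hydroxy-3,5,6-trimethoxyphenyl)prop-2-en-1-one | COc1ccc(OC)c(/C=C/C(=O)c2c(O)c(OC)cc(OC)c2OC)c1 | intermediate
7 | 2-(2,5-dimethoxyphenyl)-5,6,8-trimethoxychroman-4-one (racemic flavanone) | COc1ccc(OC)c(C2CC(=O)c3c(OC)c(OC)cc(OC)c3O2)c1 | intermediate (not isolated)
8 | 2-(2,5-dimethoxyphenyl)-3-iodo-5,6,8-trimethoxychroman-4-one (3-iodoflavanone, racemic, relative configuration not defined) | COc1ccc(OC)c(C2Oc3c(OC)cc(OC)c(OC)c3C(=O)C2I)c1 | intermediate (not isolated)
9 | 5,6,8-trimethoxy-2-(2,5-dimethoxyphenyl)-4H-chromen-4-one | COc1ccc(OC)c(-c2cc(=O)c3c(OC)c(OC)cc(OC)c3o2)c1 | target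

**Totals**
Total step count: 3. Longest linear sequence: 3 steps (1 → 3 → 6 → 9).

**Steps most likely to fail, with fallbacks**

Step 1 (oxidation of the very electron-rich arene, or over-demethylation by AlCl3). The fallback sets out from 1 and comes back at 3, separating C–C bond formation from ether cleavage. Directed ortho-metalation of 1 (n-BuLi, TMEDA, THF, 0 °C) gives 2,3,5,6-tetramethoxyphenyllithium F1. Addition of N-methoxy-N-methylacetamide at −78 °C gives the tetrahedral lithium 1-[methoxy(methyl)amino]-1-(2,3,5,6-tetramethoxyphenyl)ethanolate F2, which collapses on NH4Cl quench to ketone 2, isolated this time. BCl3 (1.1 equiv, CH2Cl2, −78 to 0 °C) then removes one carbonyl-chelated ortho methyl group to give 3.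

Step 2 (sluggish aldol of the di-ortho-substituted ketone, or mixtures with flavanone). The fallback sets out from 3 and comes back at 9, replacing the chalcone by a Baker–Venkataraman sequence. O-Acylation of 3 with commercial 2,5-dimethoxybenzoyl chloride (pyridine, DMAP cat., rt) gives 2-acetyl-3,4,6-trimethoxyphenyl 2,5-dimethoxybenzoate F3. KOH in pyridine at 50 °C effects the acyl migration to 1-(2,5-dimethoxyphenyl)-3-(2-hydroxy-3,5,6-trimethoxyphenyl)propane-1,3-dione F4. Cyclodehydration (cat. H2SO4, AcOH, 100 °C) gives 9 directly.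

Step 3 (ring iodination or partial 5-O-demethylation in hot I2/DMSO). The fallback sets out from 6 and comes back at 9, splitting ring closure from oxidation and using no iodine. Chalcone 6 is isomerised with NaOAc in refluxing EtOH to flavanone 7, which is isolated and then dehydrogenated with DDQ in refluxing dioxane to 9. This fallback makes no new compound (F0).

**Further compounds**
F1 | step 1 | 2,3,5,6-tetramethoxyphenyllithium | [Li]c1c(OC)c(OC)cc(OC)c1OC
F2 | step 1 | lithium 1-[methoxy(methyl)amino]-1-(2,3,5,6-tetramethoxyphenyl)ethanolate | [Li]OC(C)(N(C)OC)c1c(OC)c(OC)cc(OC)c1OC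
F3 | step 2 | 2-acetyl-3,4,6-trimethoxyphenyl 2,5-dimethoxybenzoate | COc1ccc(OC)c(C(=O)Oc2c(OC)cc(OC)c(OC)c2C(C)=O)c1
F4 | step 2 | 1-(2,5-dimethoxyphenyl)-3-(2-hydroxy-3,5,6-trimethoxyphenyl)propane-1,3-dione | COc1ccc(OC)c(C(=O)CC(=O)c2c(O)c(OC)cc(OC)c2OC)c1
F0 | step 3 | none | none
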